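Late in Thursday's flask L stands still: the readings at 8.00 min and 20.0 min average 19.7% of the charge.

| flask | G | Q | temperature | remark | time |
|---|---|---|---|---|---|
| Thursday's | 20 mM | 50 mM | 25 °C | the very flask that is asked about, followed so far |  |
| Monday's | 20 mM | 50 mM | 20 °C | run made earlier |  |
| flask | 20 mM | 50.0 mM | 25 °C |  | 20 min |

| run | time / min | L / % | G / % |
|---|---|---|---|
| Thursday's | 1.50 | 9.0 | 34.0 |
| Thursday's | 4.00 | 17.1 | 0.1 |
| Thursday's | 8.00 | 19.9 | 0 |
| Thursday's | 20.0 | 19.5 | 0.4 |
| Monday's | 1.50 | 9.4 | 39.0 |
| Monday's | 4.00 | 22.9 | 0 |
| Monday's | 8.00 | 29.8 | 0 |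
| Monday's | 20.0 | 31.9 | 0.6 |

(scatter of a reading: 0.5 percentage points)

- alpha: change nothing and wait 10 min more
- eta: at 20 min add Q, 50.0% of the amount charged, then wait 10 min
- epsilon: at 20 min raise the temperature by 10 K, then wait 10 min

- additions bring no volume worth counting
- the numbers in the tables scatter with a standard deviation of 0.5 percentage points
- at the start none of G is in solution
- a reading or a percentage of L counts all its forms, free or not

- L, in percent of the G first charged, at 20 min
- which option adds most L ("none" when 2 percentage points or less is all one gets) (alpha / eta / epsilon / none)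
- L present, in percent of the G first charged, after alpha
- L present, in percent of the G first charged, after eta

Now watch the rate of L, not the amounts. If a rate loses the same share each minute, its whole sum is the start rate times a time constant. Over the first 1.50 min Thursday's mean rate is 0.0600 min⁻¹ of the charge, so a first round gives 3.28 min. But on this picture that mean has already faded, so the picture's start rate must be higher. You put the answer back in and go round until it stops moving, and you reach the fading time 2.46 min, the plateau divided by the start rate, which is then 0.0802 min⁻¹. This is rough: at 4.00 min the curve gives 15.8% against a reading of 17.1%.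

The same reckoning on Monday's cooler flask gives 4.30 min and a start rate of 0.0742 min⁻¹. Read from these two runs, which differ in temperature, the fading time is shorter in the warmer flask by a factor of 1.75, while the start rate differs by a factor of 1.08, which is less.

On this curve Thursday's rate at 20 min stands at 2.92 × 10⁻⁴ of its start, so I reckon on no gain from alpha. If the fade is Q dying, I would expect half a charge of Q to restart L at half the start rate with the same fading time, and my own reckoning for eta is then about 29.5%.

The forecast says 19.7% now, 19.7% after alpha, 30% after eta, and picks eta: “Fresh Q should then restart L”.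

The flask gives 19.7%, 19.7% after alpha and 41.7% after eta, a gain of 22 percentage points, with eta best.

    Q → E (k = 0.0110 s⁻¹, Ea = 76.0 kJ mol⁻¹)
    G ⇌ X, rate k2*(cs2 - [X]) while solid is left; crystals form when [X] > cs2 (solubility = 12.0 mM, k = 0.0170 s⁻¹)
    J ⇌ L, rate k3*(cs3 - [L]) while solid is left; crystals form when [L] > cs3 (solubility = 6.60 mM, k = 0.730 s⁻¹)
    X + Q → L (k = 0.350 M⁻¹ s⁻¹, Ea = 64.0 kJ mol⁻¹)
    G + L → Z (k = 2.30 M⁻¹ s⁻¹, Ea = 53.0 kJ mol⁻¹)
    (constants at 25 °C)

Divided by the fading time, the gain from eta asks a start rate of 0.0897 min⁻¹ of the charge, faster than the 0.0802 min⁻¹ reckoned for Thursday's first charge, and in Thursday's flask at 0.864 min the path from Q to E uses Q 5.7 times as fast as the path from X + Q to L, with half-lives of 1.1 min against 6.0 min. Carrying Thursday's start rate, as an amount, and its fading time to a flask charged with 8.0 mM of G gives 49.2% of that charge, and that flask stands at 61.5%.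

The earlier runs and the new flask were computed for an exercise; noise was put on by code.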